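Remark: the target SMILES is read as 7α-acetoxylabda-8(17),12E,14-trien-19-oic acid, (4S,5R,7R,9R,10R), with the C19 carboxyl axial (β) and cis to the C10 methyl.

Assumption: the sense of induction of the (1R,2S,5R)-8-phenylmenthyl ester in step 6 is taken from the stacking model given there; if the opposite sense were found, the enantiomeric alcohol would be used and nothing else changes.

Labdane numbering is used throughout: decalin C1–C10, side chain C11–C16 on C9 (C16 = methyl on C13), C17 = methylene carbon on C8, C18 (α) and C19 (β) on C4, C20 = methyl on C10.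

## The problem

The target is a trans-decalin in which ring A (C1–C5, C10) and ring B (C5–C10) share the C5–C10 bond. Two quaternary carbons, C4 and C10, sit 1,3 to each other and both carry a β-axial carbon substituent (C19 carboxyl, C20 methyl). C4 carries a methyl and a carboxyl that must be told apart. The axial, neopentyl carboxyl cannot be released from an ordinary ester under conditions an allylic acetate survives, so the acid has to be free before the acetate is put on. C4, C5, C10 and C9 are contiguous and are fixed relative to each other by the way the two rings close; only their absolute sense needs an outside source. C7 is isolated but sits on the rigid ring next to C8=C17, where the α face is open and the β face is covered by C20, so the bicycle can control it. Ring B holds a 1,1-disubstituted exocyclic alkene flanked by the axial acetate and the C9 side chain; it isomerises into the ring under acid and the acetate can ionise or suffer SN2′. The (12E)-3-methylpenta-2,4-dienyl chain is sensitive to acid, oxidants and radicals and must appear late with defined geometry. The feature that opens the key step is that C4 is both the α-carbon of the C19 carboxyl and the head of an isoprenoid chain: C5/C10 and C8/C9 are the carbons of two E-trisubstituted alkenes carrying the C20 and C17 methyls. A C19–C4–C3 β-keto ester radical can therefore close C4–C5 and C10–C9, and the C8 radical next to the C17 methyl becomes the C8=C17 methylene.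

## Retrosynthesis

**21 ⇒ 20.** The C7 O–acyl bond is cut last. The acetate would not survive the hydride, base or coupling steps, and acylation of hydroxy acid 20 touches no stereocentre.

**20 ⇒ 18 + 19.** The C13–C14 bond is cut, so the diene comes from alkenyl iodide 18 and potassium vinyltrifluoroborate 19. A cut at C12=C13 would need a C12 aldehyde and an olefination of uncertain E/Z ratio; a cut at C11–C12 would need substitution at a hindered carbon next to C9. The forward coupling must keep the 12E geometry and tolerate a free acid and alcohol.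

**18 ⇒ 17 ⇒ 15 ⇒ 13.** The C7–O bond is cut by an allylic ene/[2,3] transform on the C8=C17 alkene of acid 17; the 7α-hydrogen is the one aligned with the π system on the open face. Acid 17 comes from alcohol 15 by oxidation, and the iodoalkene of 15 from the but-2-ynyl group of 13 by hydrozirconation–iodination. The alkyne is an inert stand-in for the diene through the radical and hydride steps. The iodoalkene, unlike the alkyne or the diene, is a poor partner for the C7 oxidation.

**13 ⇒ 12 ⇒ 10.** The auxiliary ester is cleaved reductively and the C3 carbonyl of 10 is removed. Both are the price of the key step; neither touches a stereocentre.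

**10 ⇒ 9 (key).** The C4–C5 and C9–C10 bonds are cut and C8=C17 is returned to a methyl-bearing alkene carbon. The precursor 9 is an acyclic E,E-dienyne 2-methyl-3-oxo ester whose only fixed stereocentres are those of the auxiliary; the product has two rings, four contiguous stereocentres, both quaternary carbons and the exocyclic alkene. An oxygen placed at C7 of the chain could not set the absolute sense, because the first, irreversible closure (C4–C5) occurs three atoms away from it. The controller therefore sits on the C19 ester, at the radical carbon itself.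

**9 ⇒ 3 + 8.** The C1–C2 bond is cut: γ-alkylation of the dianion of auxiliary ester 3 with allylic bromide 8. This fixes the C5=C10 geometry in the electrophile.

**8 ⇒ 7 ⇒ 6 ⇒ 4 + 5; 3 ⇒ 1 + 2.** Bromide 8 comes from alcohol 7, made by allylic oxidation of the E-methyl of dienyne 6. Dienyne 6 is the coupling product of geranyl bromide 4 and 1-propynylmagnesium bromide 5, which forms C11–C12 and brings the E C8=C9 alkene from the chiral-pool-free terpene. Ester 3 is the transesterification product of 1 and 2.

## Roads not taken

Alternative 1: Ring-by-ring construction, the most obvious route. Ring A is cut from ring B at a Robinson annulation, starting from (S)-Wieland–Miescher ketone A1. The forward key step is reductive carbomethoxylation of the enone, then α-face methylation, giving keto ester A2 with the correct axial ester. C3 must still be deoxygenated, and the C9 ketone has to be turned, atom by atom, into the C9 side chain next to the quaternary C10, the C8 methylene and the C7 oxygen. The chosen plan forms C4–C5, C9–C10 and C8=C17 in one step and carries the side-chain carbons in the precursor.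

Alternative 2: Epoxide-initiated bicyclisation. The same two ring bonds are cut, but the trigger is the C3–C4 epoxide of epoxy alcohol A4, made by Sharpless asymmetric epoxidation of the farnesyl-type allylic alcohol A3. Titanocene(III)-mediated radical cyclisation would give diol A5 with secure absolute control and an exocyclic alkene. The planar C4 radical loses the epoxide geometry, and the smaller methyl is expected to take the axial position beside C20, so the oxygenated carbon ends equatorial (C18), the 4-epi series. C3–OH removal and a two-stage oxidation of the primary alcohol would still follow. In the chosen plan the dicarbonyl radical places the ester axial and C19 is already at the acid oxidation level.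

Alternative 3: Diels–Alder construction of ring A. C4–C5 and C2–C3 are cut: triene A6 (two steps from 7) reacts with 2-methylpropenal A7 under a chiral Lewis acid to give aldehyde A8, setting C4 and C5; ring B then closes by protonation at C1 and cation–olefin cyclisation. The 1-alkyl and 2-methyl groups of the diene direct the regiochemistry in opposite ways, and the α-methyl dienophile makes the endo/exo outcome uncertain. The cationic termination gives mixtures of Δ7, Δ8 and Δ8(17) alkenes, and the aldehyde must be oxidised and masked before acid is applied. The radical cascade of the chosen plan terminates regioselectively at C17 and needs no second ring-forming step.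

Key step: step 6

## Steps

Step 1
Reactants: 1 ethyl 2-methyl-3-oxobutanoate; 2 (−)-8-phenylmenthol, (1R,2S,5R)-5-methyl-2-(2-phenylpropan-2-yl)cyclohexan-1-ol
Product: 3 (1R,2S,5R)-5-methyl-2-(2-phenylpropan-2-yl)cyclohexyl 2-methyl-3-oxobutanoate (both C2 epimers)
Conditions: DMAP (0.3 equiv), toluene, reflux, EtOH distilled off
Reagents that add atoms: none
Why: DMAP-catalysed transesterification of an enolisable β-keto ester via its acylketene; removal of ethanol drives acylation of the hindered secondary alcohol, and the epimeric α-centre is of no consequence because it becomes the radical carbon.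

Step 2
Reactants: 4 geranyl bromide, (2E)-1-bromo-3,7-dimethylocta-2,6-diene; 5 1-propynylmagnesium bromide
Product: 6 (5E)-6,10-dimethylundeca-5,9-dien-2-yne
Conditions: CuI (5 mol%), THF, 0 °C to rt
Reagents that add atoms: none
Why: Cu(I)-catalysed SN2 coupling of an alkynyl Grignard reagent with a primary allylic bromide gives the skipped enyne at the unbranched terminus with the E alkene retained; this forms C11–C12.

Step 3
Reactants: 6
Product: 7 (2E,6E)-2,6-dimethylundeca-2,6-dien-9-yn-1-ol
Conditions: SeO2 (0.1 equiv), salicylic acid (0.1 equiv), t-BuOOH (2.5 equiv), CH2Cl2, 0 °C to rt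
Reagents that add atoms: tert-butyl hydroperoxide, CC(C)(C)OO
Why: Catalytic Riley oxidation (ene reaction, then [2,3]-shift) at the terminal isopropylidene, the most accessible ene partner, oxidises the methyl trans to the chain and so gives the E allylic alcohol that later fixes the C5=C10 geometry.

Step 4
Reactants: 7
Product: 8 (2E,6E)-1-bromo-2,6-dimethylundeca-2,6-dien-9-yne
Conditions: CBr4, PPh3, CH2Cl2, 0 °C
Reagents that add atoms: carbon tetrabromide, BrC(Br)(Br)Br
Why: Appel reaction; SN2 displacement at the primary allylic carbon under neutral conditions leaves both alkene geometries and the alkyne untouched.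

Step 5
Reactants: 3; 8
Product: 9 (1R,2S,5R)-5-methyl-2-(2-phenylpropan-2-yl)cyclohexyl (6E,10E)-2,6,10-trimethyl-3-oxopentadeca-6,10-dien-13-ynoate (both C2 epimers)
Conditions: NaH (1.1 equiv), THF, 0 °C; n-BuLi (1.05 equiv), 0 °C; 8, 0 °C to rt; aq. NH4Cl
Reagents that add atoms: none
Why: β-Keto ester dianion alkylation: the more basic terminal (γ) carbanion displaces the primary allylic bromide and forms C1–C2, while the α-carbon keeps the hydrogen needed for Mn(III) enolisation.

Step 6
Reactants: 9
Product: 10 (−)-8-phenylmenthyl 3-oxo-14,15-dinorlabd-8(17)-en-12-yn-19-oate (trans-decalin; 4α-CH3, 4β-CO2R*, 5α-H, 9β-but-2-ynyl, 10β-CH3, 8-methylene)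
Conditions: Mn(OAc)3·2H2O (2.2 equiv), Cu(OAc)2·H2O (1.0 equiv), degassed AcOH, rt
Reagents that add atoms: none
Why: Mn(III) enolate formation and inner-sphere electron transfer give the electrophilic C4 radical, which adds 6-endo-trig to C5 of the C5=C10 alkene; the tertiary C10 radical adds 6-endo-trig to C9 of the C8=C9 alkene; and the tertiary C8 radical is captured by Cu(II) and loses a C17 hydrogen by syn β-elimination, Mn(III) returning Cu(I) to Cu(II). The closest known reaction type is the Mn(OAc)3/Cu(OAc)2 oxidative free-radical polycyclisation of α-substituted β-keto esters bearing E-trisubstituted alkenes, including 8-phenylmenthyl esters as chiral controllers. Ring A closes 6-endo because attack at the less substituted terminus C5 gives a tertiary radical and a 5-exo closure would build a strained acylcyclopentane; ring B closes 6-endo through a chair onto the planar C10 radical. C4 and C5 are set together in the first chair: the radical reacts in the conformer with the ester carbonyl anti to the ketone, which places CO2R* axial (β) and CH3 equatorial, with the C6 chain equatorial at C5. C10 follows from equatorial bond formation (trans-decalin, CH3 axial), and C9 from the E geometry of C8=C9, which puts C11 equatorial and 9-H axial (α). The absolute sense is decided in the first, irreversible closure: the phenyl ring of the auxiliary stacks over the Si face of C4, so C5 bonds to the Re face. The step needs face selectivity (the minor series is a separable diastereomer), exo rather than endo alkene formation (the freely rotating C17 hydrogens reach the syn-periplanar geometry most easily) and an inert alkyne (no feasible ring size from C8 or C10, and the electrophilic C4 radical prefers the electron-rich alkene).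

Step 7
Reactants: 10
Product: 12 (−)-8-phenylmenthyl 14,15-dinorlabd-8(17)-en-12-yn-19-oate, via tosylhydrazone 11 (not isolated)
Conditions: TsNHNH2, PPTS (cat.), EtOH, reflux; solvent exchange; catecholborane, CHCl3, 0 °C to rt; NaOAc·3H2O, reflux
Reagents that add atoms: none
Why: Reduction of a ketone tosylhydrazone to the methylene compound by hydride transfer from catecholborane, loss of sulfinate and N2 extrusion from the diazene (a mild variant of the Wolff–Kishner/Caglioti reduction); no base strong enough for retro-Claisen opening is present and the alkyne and alkene are not hydroborated at this temperature.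

Step 8
Reactants: 12
Product: 13 14,15-dinorlabd-8(17)-en-12-yn-19-ol
Conditions: LiAlH4 (3 equiv), THF, 0 °C to reflux; Fieser work-up; 2 recovered by chromatography
Reagents that add atoms: none
Why: Hydride reduction releases the auxiliary from the axial, neopentyl ester, which hydrolysis could not do; the isolated alkyne and alkene are inert to LiAlH4.

Step 9
Reactants: 13
Product: 15 (12E)-13-iodo-14,15-dinorlabda-8(17),12-dien-19-ol, via alkenylzirconocene 14 (not isolated)
Conditions: Cp2Zr(H)Cl (3 equiv), THF, rt to 40 °C; I2 (1.2 equiv), 0 °C; aq. Na2S2O3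
Reagents that add atoms: iodine, II
Why: Hydrozirconation–iodination: after the first equivalent has turned the hydroxyl into a zirconium alkoxide, Zr–H adds syn to the alkyne and, with excess hydride, equilibrates to place Zr on C13 (methyl side, away from the branched C11–C9 side); iodinolysis with retention gives the 12E iodoalkene, and the hindered C8=C17 alkene reacts far more slowly than the alkyne.

Step 10
Reactants: 15
Product: 17 (12E)-13-iodo-14,15-dinorlabda-8(17),12-dien-19-oic acid, via aldehyde 16 (not isolated)
Conditions: Dess–Martin periodinane, NaHCO3, CH2Cl2, rt; then NaClO2, NaH2PO4, 2-methyl-2-butene, t-BuOH/H2O, rt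
Reagents that add atoms: sodium chlorite, [Na+].[O-]Cl=O
Why: Dess–Martin oxidation to the axial aldehyde, then Pinnick oxidation with a hypochlorite scavenger; both are near neutral, so the exocyclic alkene does not migrate, the alkenyl iodide is untouched and the quaternary C4 cannot epimerise.

Step 11
Reactants: 17
Product: 18 (12E)-7α-hydroxy-13-iodo-14,15-dinorlabda-8(17),12-dien-19-oic acid
Conditions: SeO2 (0.5 equiv), t-BuOOH (3 equiv), CH2Cl2, rt
Reagents that add atoms: tert-butyl hydroperoxide, CC(C)(C)OO
Why: Riley oxidation: ene reaction at C17 with removal of the axial 7α-H, then a [2,3]-shift that restores C8=C17 and delivers oxygen to C7 on the same α face; the β face is shielded by the axial C20 methyl, the tertiary C9–H is hindered and disfavoured (CH2 before CH), and the iodoalkene is too electron-poor for the ene step.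

Step 12
Reactants: 18; 19 potassium vinyltrifluoroborate
Product: 20 7α-hydroxylabda-8(17),12E,14-trien-19-oic acid
Conditions: PdCl2(dppf) (5 mol%), Cs2CO3 (4 equiv), THF/H2O 9:1, 65 °C; acidify to pH 4
Reagents that add atoms: none
Why: Suzuki–Miyaura coupling forms C13–C14 with retention of the alkenyl iodide geometry and reveals the 12E,14-diene; carboxylate and free hydroxyl are tolerated under aqueous carbonate, which would endanger an acetate, hence coupling before acetylation.

Step 13
Reactants: 20
Product: 21 7α-acetoxylabda-8(17),12E,14-trien-19-oic acid (target)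
Conditions: Ac2O (5 equiv), pyridine, DMAP (0.1 equiv), CH2Cl2, 0 °C to rt; aq. NaHCO3, then citric acid to pH 4
Reagents that add atoms: acetic anhydride, CC(=O)OC(C)=O
Why: DMAP-catalysed O-acylation of the axial allylic alcohol leaves the C7 configuration untouched; any mixed anhydride at the hindered carboxyl is hydrolysed in the bicarbonate work-up, and no acid strong enough to ionise the allylic acetate or isomerise the diene is used.

## Compound list

1 | ethyl 2-methyl-3-oxobutanoate | CCOC(=O)C(C)C(C)=O | starting material
2 | (−)-8-phenylmenthol, (1R,2S,5R)-5-methyl-2-(2-phenylpropan-2-yl)cyclohexan-1-ol | O[C@@H]1C[C@H](C)CC[C@H]1C(C)(C)c1ccccc1 | starting material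
3 | (1R,2S,5R)-8-phenylmenthyl 2-methyl-3-oxobutanoate (C2 epimers) | CC(=O)C(C)C(=O)O[C@@H]1C[C@H](C)CC[C@H]1C(C)(C)c1ccccc1 | intermediate
4 | geranyl bromide | CC(C)=CCC/C(C)=C/CBr | starting material
5 | 1-propynylmagnesium bromide | CC#C[Mg]Br | starting material
6 | (5E)-6,10-dimethylundeca-5,9-dien-2-yne | CC#CC/C=C(C)/CCC=C(C)C | intermediate
7 | (2E,6E)-2,6-dimethylundeca-2,6-dien-9-yn-1-ol | CC#CC/C=C(C)/CC/C=C(C)/CO | intermediate
8 | (2E,6E)-1-bromo-2,6-dimethylundeca-2,6-dien-9-yne | CC#CC/C=C(C)/CC/C=C(C)/CBr | intermediate
9 | (1R,2S,5R)-8-phenylmenthyl (6E,10E)-2,6,10-trimethyl-3-oxopentadeca-6,10-dien-13-ynoate (C2 epimers) | CC#CC/C=C(C)/CC/C=C(C)/CCC(=O)C(C)C(=O)O[C@@H]1C[C@H](C)CC[C@H]1C(C)(C)c1ccccc1 | intermediate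
10 | (−)-8-phenylmenthyl 3-oxo-14,15-dinorlabd-8(17)-en-12-yn-19-oate | CC#CC[C@H]1C(=C)CC[C@@H]2[C@]1(C)CCC(=O)[C@]2(C)C(=O)O[C@@H]3C[C@H](C)CC[C@H]3C(C)(C)c3ccccc3 | intermediate
11 | 3-tosylhydrazone of 10 | CC#CC[C@H]1C(=C)CC[C@@H]2[C@]1(C)CCC(=NNS(=O)(=O)c3ccc(C)cc3)[C@]2(C)C(=O)O[C@@H]4C[C@H](C)CC[C@H]4C(C)(C)c5ccccc5 | intermediate (not isolated)
12 | (−)-8-phenylmenthyl 14,15-dinorlabd-8(17)-en-12-yn-19-oate | CC#CC[C@H]1C(=C)CC[C@@H]2[C@]1(C)CCC[C@]2(C)C(=O)O[C@@H]3C[C@H](C)CC[C@H]3C(C)(C)c3ccccc3 | intermediate
13 | 14,15-dinorlabd-8(17)-en-12-yn-19-ol | CC#CC[C@H]1C(=C)CC[C@@H]2[C@]1(C)CCC[C@]2(C)CO | intermediate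
14 | (12E)-13-(chloridozirconocenyl)-14,15-dinorlabda-8(17),12-dien-19-yl chloridozirconocene alkoxide | C/C(=C\C[C@H]1C(=C)CC[C@@H]2[C@]1(C)CCC[C@]2(C)CO[Zr](Cl)(C3C=CC=C3)C3C=CC=C3)[Zr](Cl)(C3C=CC=C3)C3C=CC=C3 | intermediate (not isolated)
15 | (12E)-13-iodo-14,15-dinorlabda-8(17),12-dien-19-ol | C/C(I)=C\C[C@H]1C(=C)CC[C@@H]2[C@]1(C)CCC[C@]2(C)CO | intermediate
16 | (12E)-13-iodo-14,15-dinorlabda-8(17),12-dien-19-al | C/C(I)=C\C[C@H]1C(=C)CC[C@@H]2[C@]1(C)CCC[C@]2(C)C=O | intermediate (not isolated)
17 | (12E)-13-iodo-14,15-dinorlabda-8(17),12-dien-19-oic acid | C/C(I)=C\C[C@H]1C(=C)CC[C@@H]2[C@]1(C)CCC[C@]2(C)C(=O)O | intermediate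
18 | (12E)-7α-hydroxy-13-iodo-14,15-dinorlabda-8(17),12-dien-19-oic acid | C/C(I)=C\C[C@H]1C(=C)[C@H](O)C[C@@H]2[C@]1(C)CCC[C@]2(C)C(=O)O | intermediate
19 | potassium vinyltrifluoroborate | [K+].C=C[B-](F)(F)F | starting material
20 | 7α-hydroxylabda-8(17),12E,14-trien-19-oic acid | C=C/C(C)=C/C[C@H]1C(=C)[C@H](O)C[C@@H]2[C@]1(C)CCC[C@]2(C)C(=O)O | intermediate
21 | 7α-acetoxylabda-8(17),12E,14-trien-19-oic acid | C=C/C(C)=C/C[C@H]1C(=C)[C@H](OC(C)=O)C[C@@H]2[C@]1(C)CCC[C@]2(C)C(=O)O | target

## Step count and least certain steps

Total: 13 steps. Longest linear sequence: 12 steps (4 → 21, steps 2–13); step 1 is a one-step side branch.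

**Step 6 (key).** The most likely failure is poor facial discrimination: the auxiliary acts through a single stacked conformer of a flexible ester, so the wrong-face closure may compete. The dicarbonyl conformation also decides whether the ester ends axial, and the C8 radical may partition towards endocyclic alkenes. The fallback sets out from 8 and returns at 13; it no longer forms the quaternary centre in the cyclisation. (+)-8-Phenylmenthol is acylated with 2,2,6-trimethyl-4H-1,3-dioxin-4-one (xylene, 140 °C) to (1S,2R,5S)-8-phenylmenthyl 3-oxobutanoate F1. Its dianion is alkylated with 8 to the α-unsubstituted keto ester F2. Mn(OAc)3/Cu(OAc)2 with Yb(OTf)3 in CF3CH2OH at 0 °C cyclises the metal-chelated radical to the enolisable bicyclic keto ester F3; the two carbonyls are now syn, so the stacking model calls for the enantiomeric auxiliary. C-Methylation of F3 (K2CO3, MeI, acetone) from the α face, anti to the C10 methyl, gives the 4α-methyl-4β-ester F4. F4 is deoxygenated as in step 7 through its tosylhydrazone F5 to the ester F6, and LiAlH4 reduction of F6 gives 13.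

**Step 7.** Hydrazone formation may be slow or incomplete at the C3 carbonyl, which is flanked by the quaternary C4; forcing conditions then invite retro-Claisen opening of ring A. The fallback sets out from 10 and returns at 12. NaBH4 (MeOH/THF, 0 °C) gives the 3β-alcohol F7; NaH, CS2 and MeI give the S-methyl xanthate F8; Barton–McCombie reduction (Bu3SnH, AIBN, toluene, reflux) gives 12.

**Step 11.** Over-oxidation of the allylic alcohol to the enone, incomplete α-selectivity and a competing ene reaction at C9–H would all erode the yield of 18. The fallback sets out from 17 and returns at 21; the stereocentre is set by hydride delivery and inversion instead of the pericyclic sequence. All C7-oxidised material (stoichiometric SeO2, then Dess–Martin periodinane) is taken to the 7-oxo acid F9. Luche reduction (NaBH4, CeCl3, MeOH, −78 °C; axial attack from the α face) gives the 7β-alcohol F10. Mitsunobu reaction with excess acetic acid (PPh3, DIAD, toluene) inverts C7 and gives the 7α-acetate F11. Stille coupling of F11 with tributyl(vinyl)stannane (Pd2(dba)3, AsPh3, NMP, rt) gives 21 under neutral conditions.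

**Step 3.** Site selectivity may be lost through an ene reaction at the internal alkene or propargylic oxidation, and the alcohol may over-oxidise to the enal. The fallback sets out from 4 and returns at 7; the oxidation is done while an allylic acetate deactivates the neighbouring alkene. Bromide 4 and KOAc (DMF) give geranyl acetate F12. SeO2/t-BuOOH gives (2E,6E)-8-hydroxy-3,7-dimethylocta-2,6-dienyl acetate F13. Pd(PPh3)4-catalysed coupling of the allylic acetate of F13 with the alkynylzinc made from 5 and ZnCl2 (2.2 equiv, the first deprotonates the hydroxyl) gives 7.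

## Further compounds

F1 | step 6 | (1S,2R,5S)-8-phenylmenthyl 3-oxobutanoate | CC(=O)CC(=O)O[C@H]1C[C@@H](C)CC[C@@H]1C(C)(C)c1ccccc1
F2 | step 6 | (1S,2R,5S)-8-phenylmenthyl (6E,10E)-6,10-dimethyl-3-oxopentadeca-6,10-dien-13-ynoate | CC#CC/C=C(C)/CC/C=C(C)/CCC(=O)CC(=O)O[C@H]1C[C@@H](C)CC[C@@H]1C(C)(C)c1ccccc1
F3 | step 6 | (+)-8-phenylmenthyl 3-oxo-14,15,18-trinorlabd-8(17)-en-12-yn-19-oate (C4 enolisable) | CC#CC[C@H]1C(=C)CC[C@@H]2[C@]1(C)CCC(=O)C2C(=O)O[C@H]3C[C@@H](C)CC[C@@H]3C(C)(C)c3ccccc3
F4 | step 6 | (+)-8-phenylmenthyl 3-oxo-14,15-dinorlabd-8(17)-en-12-yn-19-oate | CC#CC[C@H]1C(=C)CC[C@@H]2[C@]1(C)CCC(=O)[C@]2(C)C(=O)O[C@H]3C[C@@H](C)CC[C@@H]3C(C)(C)c3ccccc3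
F5 | step 6 | 3-tosylhydrazone of F4 | CC#CC[C@H]1C(=C)CC[C@@H]2[C@]1(C)CCC(=NNS(=O)(=O)c3ccc(C)cc3)[C@]2(C)C(=O)O[C@H]4C[C@@H](C)CC[C@@H]4C(C)(C)c5ccccc5
F6 | step 6 | (+)-8-phenylmenthyl 14,15-dinorlabd-8(17)-en-12-yn-19-oate | CC#CC[C@H]1C(=C)CC[C@@H]2[C@]1(C)CCC[C@]2(C)C(=O)O[C@H]3C[C@@H](C)CC[C@@H]3C(C)(C)c3ccccc3
F7 | step 7 | (−)-8-phenylmenthyl 3β-hydroxy-14,15-dinorlabd-8(17)-en-12-yn-19-oate | CC#CC[C@H]1C(=C)CC[C@@H]2[C@]1(C)CC[C@H](O)[C@]2(C)C(=O)O[C@@H]3C[C@H](C)CC[C@H]3C(C)(C)c3ccccc3
F8 | step 7 | S-methyl xanthate of F7 | CC#CC[C@H]1C(=C)CC[C@@H]2[C@]1(C)CC[C@H](OC(=S)SC)[C@]2(C)C(=O)O[C@@H]3C[C@H](C)CC[C@H]3C(C)(C)c3ccccc3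
F9 | step 11 | (12E)-13-iodo-7-oxo-14,15-dinorlabda-8(17),12-dien-19-oic acid | C/C(I)=C\C[C@H]1C(=C)C(=O)C[C@@H]2[C@]1(C)CCC[C@]2(C)C(=O)O
F10 | step 11 | (12E)-7β-hydroxy-13-iodo-14,15-dinorlabda-8(17),12-dien-19-oic acid | C/C(I)=C\C[C@H]1C(=C)[C@@H](O)C[C@@H]2[C@]1(C)CCC[C@]2(C)C(=O)O
F11 | step 11 | (12E)-7α-acetoxy-13-iodo-14,15-dinorlabda-8(17),12-dien-19-oic acid | C/C(I)=C\C[C@H]1C(=C)[C@H](OC(C)=O)C[C@@H]2[C@]1(C)CCC[C@]2(C)C(=O)O
F12 | step 3 | geranyl acetate | CC(C)=CCC/C(C)=C/COC(C)=O
F13 | step 3 | (2E,6E)-8-hydroxy-3,7-dimethylocta-2,6-dienyl acetate | OC/C(C)=C/CC/C(C)=C/COC(C)=O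
A1 | alternative 1 | (S)-Wieland–Miescher ketone | C[C@]12CCC(=O)C=C1CCCC2=O
A2 | alternative 1 | methyl 9,9-ethylenedioxy-3-oxo-11,12,13,14,15,16,17-heptanorlabdan-19-oate (5α-H, 10β-CH3) | C12(OCCO1)CCC[C@@H]3[C@]2(C)CCC(=O)[C@]3(C)C(=O)OC
A3 | alternative 2 | (2E,6E,10E)-2,6,10-trimethylpentadeca-2,6,10-trien-13-yn-1-ol | CC#CC/C=C(C)/CC/C=C(C)/CC/C=C(C)/CO
A4 | alternative 2 | (2S,3S,6E,10E)-2,3-epoxy-2,6,10-trimethylpentadeca-6,10-dien-13-yn-1-ol | CC#CC/C=C(C)/CC/C=C(C)/CC[C@@H]1O[C@@]1(C)CO
A5 | alternative 2 | 14,15-dinorlabd-8(17)-en-12-yne-3β,18-diol | CC#CC[C@H]1C(=C)CC[C@@H]2[C@]1(C)CC[C@H](O)[C@@]2(C)CO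
A6 | alternative 3 | (3E,7E)-3,7-dimethyldodeca-1,3,7-trien-10-yne | C=C/C(C)=C/CC/C(C)=C/CC#CC
A7 | alternative 3 | 2-methylpropenal | C=C(C)C=O
A8 | alternative 3 | 1,3-dimethyl-2-[(3E)-3-methyloct-3-en-6-ynyl]cyclohex-3-ene-1-carbaldehyde (formyl cis to the C2 chain) | O=C[C@@]1(C)CCC=C(C)[C@H]1CC/C(C)=C/CC#CC
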